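The route disconnects at C1 of ring B, a methine bonded to two electron-rich arenes: the guaiacyl ring through the carbon para to its hydroxyl, and ring A through the fusion carbon C8a. C1 is therefore introduced as one carbon at the aldehyde oxidation level. In the key step a Lewis acid lets this carbon arylate free guaiacol and then close ring B onto C8a, making both C1–aryl bonds and setting C1 trans to C2 in one operation. The precursor is an acyclic (E)-syringylidene succinate ester whose C2 stereocentre (silyloxymethyl) comes from an oxazolidinone-directed alkylation, with C1 stored as a dimethyl acetal so that no enolisable free aldehyde is handled.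

Key step: step 6

Remark on numbering and assumptions: ring B is numbered C1 (guaiacyl-bearing), C2 (hydroxymethyl), C3 (formyl), C4 (vinylic CH), C4a and C8a (fusion carbons, C8a next to C1); ring A is the benzo ring. The target is taken as the trans (1S,2R) isomer encoded in its SMILES. The key-step precursor 10 is the (R)-3-formyl-4-silyloxybutanoate skeleton with the formyl group protected as its dimethyl acetal. Because the acetal carbon is then the electrophile-derived arm of C2, the auxiliary must be (R)-4-benzyl-2-oxazolidinone.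

Step 1
Reactants: 1 syringaldehyde (4-hydroxy-3,5-dimethoxybenzaldehyde); 2 dimethyl succinate
Product: 3 (E)-4-(4-hydroxy-3,5-dimethoxyphenyl)-3-(methoxycarbonyl)but-3-enoic acid
Conditions: LiOMe (3.5 equiv), MeOH, reflux; then aq. HCl
Reagents that add atoms: none
Why: Stobbe condensation: the succinate enolate adds to the aldehyde, the aldolate lactonises to a paraconic ester and base-induced ring opening gives the half-ester carboxylate irreversibly with the aryl group cis to the CH2CO2H arm ((E)-alkene), the phenol being carried as its lithium phenoxide by the extra base.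

Step 2
Reactants: 3 (E)-4-(4-hydroxy-3,5-dimethoxyphenyl)-3-(methoxycarbonyl)but-3-enoic acid; 4 (R)-4-benzyl-2-oxazolidinone
Product: 6 methyl (E)-2-{2-[(R)-4-benzyl-2-oxooxazolidin-3-yl]-2-oxoethyl}-3-[3,5-dimethoxy-4-(pivaloyloxy)phenyl]acrylate, via mixed pivalic anhydride 5 (not isolated)
Conditions: PivCl (2.3 equiv), Et3N (4 equiv), THF, −20 to 0 °C; then 4 (1.3 equiv), LiCl, rt
Reagents that add atoms: pivaloyl chloride, CC(C)(C)C(=O)Cl
Why: N-acylation of an oxazolidinone through a mixed pivalic anhydride: excess PivCl/Et3N should esterify the hindered phenol and activate the acid in the same flask, and the LiCl/Et3N-activated oxazolidinone then attacks the less hindered carbonyl of 5, leaving the (E)-alkene and the methyl ester untouched.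

Step 3
Reactants: 6 methyl (E)-2-{2-[(R)-4-benzyl-2-oxooxazolidin-3-yl]-2-oxoethyl}-3-[3,5-dimethoxy-4-(pivaloyloxy)phenyl]acrylate
Product: 8 methyl (S,E)-3-[(R)-4-benzyl-2-oxooxazolidine-3-carbonyl]-2-[3,5-dimethoxy-4-(pivaloyloxy)benzylidene]-4,4-dimethoxybutanoate, via trichlorotitanium Z-enolate 7 (not isolated)
Conditions: TiCl4 (1.1 equiv), i-Pr2NEt (1.15 equiv), CH2Cl2, 0 °C; then HC(OMe)3 (2 equiv), 0 °C
Reagents that add atoms: trimethyl orthoformate, COC(OC)OC
Why: Evans alkylation of a titanium imide enolate with an orthoester: soft enolisation gives the chelated Z-enolate 7, and the dimethoxycarbenium ion from HC(OMe)3 should add to its alpha carbon on the face opposite the benzyl group of the (R)-auxiliary, which sets the future C2 (the acetal carbon becomes C1, the imide carbonyl becomes the C2 hydroxymethyl carbon) in the sense required for (2R) in the target.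

Step 4
Reactants: 8 methyl (S,E)-3-[(R)-4-benzyl-2-oxooxazolidine-3-carbonyl]-2-[3,5-dimethoxy-4-(pivaloyloxy)benzylidene]-4,4-dimethoxybutanoate
Product: 9 methyl (R,E)-2-[3,5-dimethoxy-4-(pivaloyloxy)benzylidene]-3-(hydroxymethyl)-4,4-dimethoxybutanoate
Conditions: LiBH4 (1.2 equiv), MeOH (1.2 equiv), THF, −20 to 0 °C; then pH 7 phosphate buffer
Reagents that add atoms: none
Why: Reductive cleavage of an N-acyl oxazolidinone by LiBH4: the exocyclic imide carbonyl is far more electrophilic than the conjugated methyl ester and the hindered aryl pivalate, the acetal is inert to hydride, and the cold buffered quench is meant to stop the new alkoxide from closing onto the ester; the stereocentre is not touched (its descriptor changes from S to R only through the change in priorities).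

Step 5
Reactants: 9 methyl (R,E)-2-[3,5-dimethoxy-4-(pivaloyloxy)benzylidene]-3-(hydroxymethyl)-4,4-dimethoxybutanoate
Product: 10 methyl (R,E)-3-{[(tert-butyldiphenylsilyl)oxy]methyl}-2-[3,5-dimethoxy-4-(pivaloyloxy)benzylidene]-4,4-dimethoxybutanoate
Conditions: TBDPSCl, imidazole, CH2Cl2, 0 °C to rt
Reagents that add atoms: tert-butyl(chloro)diphenylsilane, CC(C)(C)[Si](Cl)(c1ccccc1)c1ccccc1
Why: Silylation of a primary alcohol with TBDPSCl/imidazole caps the gamma-hydroxy ester before it can lactonise and installs an ether that should survive BF3·OEt2 and i-Bu2AlH and that shields one face of C1 in the next step.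

Step 6
Reactants: 10 methyl (R,E)-3-{[(tert-butyldiphenylsilyl)oxy]methyl}-2-[3,5-dimethoxy-4-(pivaloyloxy)benzylidene]-4,4-dimethoxybutanoate; 11 guaiacol (2-methoxyphenol)
Product: 13 methyl (1S,2R)-2-{[(tert-butyldiphenylsilyl)oxy]methyl}-1-(4-hydroxy-3-methoxyphenyl)-6,8-dimethoxy-7-(pivaloyloxy)-1,2-dihydronaphthalene-3-carboxylate, via benzylic methyl ether 12 (not isolated)
Conditions: 11 (5 equiv), BF3·OEt2 (3 equiv), CH2Cl2 (0.02 M), −78 to −20 °C
Reagents that add atoms: none
Why: Proposed new method: BF3 ionises the dimethyl acetal of 10 to a methoxycarbenium ion at C1, guaiacol attacks it through the carbon para to its hydroxyl to give ether 12, and BF3 then ionises 12 to the O-protonated para-quinone methide, which ring A captures through C8a; should ring A reach C1 first, the cyclic benzylic ether so formed ionises and is arylated by guaiacol to the same product. The closest known reaction types are the Lewis-acid Friedel–Crafts arylation of acetals by phenols and the acid-induced closure of para-oxygenated benzylic cations onto a cis-held aryl ring used for aryldihydronaphthalene lignans; their tandem use on a C1 flanked by an sp3 stereocentre carrying a removable proton has not been shown. Ring B closes by a six-membered Friedel–Crafts alkylation (6-exo-trig at the quinone methide carbon, C8a as nucleophile), which the (E)-alkene allows by holding ring A cis to C2. The new C1 stereocentre is controlled by C2: the last C–C bond should form on the face of the planar C1 cation anti to the silyloxymethyl group, giving the 1,2-trans (1S,2R) product with both substituents pseudoaxial, away from the C8 methoxy group and the C3 ester. The step needs para selectivity on guaiacol (secured by the free hydroxyl as the stronger donor and by the bulk of the electrophile), a single arylation (secured by intramolecular capture of the second cation; the symmetric ring A offers one kind of free position) and an intact C2 (secured by releasing the cation from the acetal at low temperature in the presence of the nucleophile, so that no free aldehyde can enolise).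

Step 7
Reactants: 13 methyl (1S,2R)-2-{[(tert-butyldiphenylsilyl)oxy]methyl}-1-(4-hydroxy-3-methoxyphenyl)-6,8-dimethoxy-7-(pivaloyloxy)-1,2-dihydronaphthalene-3-carboxylate
Product: 14 (1S,2R)-2-{[(tert-butyldiphenylsilyl)oxy]methyl}-1-(4-hydroxy-3-methoxyphenyl)-3-(hydroxymethyl)-6,8-dimethoxy-1,2-dihydronaphthalen-7-ol
Conditions: i-Bu2AlH (7 equiv), CH2Cl2, −78 to 0 °C; then aq. potassium sodium tartrate
Reagents that add atoms: none
Why: i-Bu2AlH reduction: after deprotonating the phenol, the hydride should reduce the conjugated ester in 1,2 fashion to the allylic alcohol and cleave the aryl pivalate to the free ring A phenol, while the silyl ether, the C3=C4 alkene and both stereocentres are not affected.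

Step 8
Reactants: 14 (1S,2R)-2-{[(tert-butyldiphenylsilyl)oxy]methyl}-1-(4-hydroxy-3-methoxyphenyl)-3-(hydroxymethyl)-6,8-dimethoxy-1,2-dihydronaphthalen-7-ol
Product: 15 (1S,2R)-2-{[(tert-butyldiphenylsilyl)oxy]methyl}-7-hydroxy-1-(4-hydroxy-3-methoxyphenyl)-6,8-dimethoxy-1,2-dihydronaphthalene-3-carbaldehyde
Conditions: activated MnO2 (15 equiv), CH2Cl2, rt
Reagents that add atoms: none
Why: Chemoselective MnO2 oxidation of an allylic alcohol: only the C3 hydroxymethyl group is allylic (conjugated through C4 with ring A, as in sinapyl alcohol), the C2 oxygen is still silylated so that no lactol can form and be over-oxidised to a lactone, and the phenols are left free as in the oxidation of hydroxycinnamyl alcohols to their aldehydes.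

Step 9
Reactants: 15 (1S,2R)-2-{[(tert-butyldiphenylsilyl)oxy]methyl}-7-hydroxy-1-(4-hydroxy-3-methoxyphenyl)-6,8-dimethoxy-1,2-dihydronaphthalene-3-carbaldehyde
Product: 16 (1S,2R)-7-hydroxy-1-(4-hydroxy-3-methoxyphenyl)-2-(hydroxymethyl)-6,8-dimethoxy-1,2-dihydronaphthalene-3-carbaldehyde (target)
Conditions: Bu4NF (3 equiv), AcOH (3 equiv), THF, 0 °C to rt
Reagents that add atoms: none
Why: Fluoride-induced cleavage of a silyl ether: Bu4NF buffered with AcOH should remove the TBDPS group without generating phenoxides or epimerising C1 and C2 next to the enal, giving the target as its open hydroxy aldehyde.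

Compound list

1 | syringaldehyde | COc1cc(C=O)cc(OC)c1O | starting material
2 | dimethyl succinate | COC(=O)CCC(=O)OC | starting material
3 | (E)-4-(4-hydroxy-3,5-dimethoxyphenyl)-3-(methoxycarbonyl)but-3-enoic acid | COC(=O)/C(CC(=O)O)=C/c1cc(OC)c(O)c(OC)c1 | intermediate
4 | (R)-4-benzyl-2-oxazolidinone | O=C1N[C@H](Cc2ccccc2)CO1 | starting material
5 | mixed pivalic anhydride of the O-pivaloylated half-ester (not isolated) | COC(=O)/C(CC(=O)OC(=O)C(C)(C)C)=C/c1cc(OC)c(OC(=O)C(C)(C)C)c(OC)c1 | intermediate
6 | methyl (E)-2-{2-[(R)-4-benzyl-2-oxooxazolidin-3-yl]-2-oxoethyl}-3-[3,5-dimethoxy-4-(pivaloyloxy)phenyl]acrylate | COC(=O)/C(CC(=O)N1[C@H](Cc2ccccc2)COC1=O)=C/c1cc(OC)c(OC(=O)C(C)(C)C)c(OC)c1 | intermediate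
7 | trichlorotitanium Z-enolate of 6 (not isolated) | COC(=O)/C(/C=C(\O[Ti](Cl)(Cl)Cl)N1[C@H](Cc2ccccc2)COC1=O)=C/c1cc(OC)c(OC(=O)C(C)(C)C)c(OC)c1 | intermediate
8 | methyl (S,E)-3-[(R)-4-benzyl-2-oxooxazolidine-3-carbonyl]-2-[3,5-dimethoxy-4-(pivaloyloxy)benzylidene]-4,4-dimethoxybutanoate | COC(OC)[C@@H](C(=O)N1[C@H](Cc2ccccc2)COC1=O)/C(C(=O)OC)=C\c1cc(OC)c(OC(=O)C(C)(C)C)c(OC)c1 | intermediate
9 | methyl (R,E)-2-[3,5-dimethoxy-4-(pivaloyloxy)benzylidene]-3-(hydroxymethyl)-4,4-dimethoxybutanoate | COC(OC)[C@@H](CO)/C(C(=O)OC)=C\c1cc(OC)c(OC(=O)C(C)(C)C)c(OC)c1 | intermediate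
10 | methyl (R,E)-3-{[(tert-butyldiphenylsilyl)oxy]methyl}-2-[3,5-dimethoxy-4-(pivaloyloxy)benzylidene]-4,4-dimethoxybutanoate (key-step precursor, formyl group as dimethyl acetal) | COC(OC)[C@@H](CO[Si](c1ccccc1)(c1ccccc1)C(C)(C)C)/C(C(=O)OC)=C\c1cc(OC)c(OC(=O)C(C)(C)C)c(OC)c1 | intermediate
11 | guaiacol | COc1ccccc1O | starting material
12 | benzylic methyl ether from the first arylation, mixture of C1 epimers (not isolated) | COc1cc(C(OC)[C@@H](CO[Si](c2ccccc2)(c2ccccc2)C(C)(C)C)/C(C(=O)OC)=C\c2cc(OC)c(OC(=O)C(C)(C)C)c(OC)c2)ccc1O | intermediate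
13 | methyl (1S,2R)-2-{[(tert-butyldiphenylsilyl)oxy]methyl}-1-(4-hydroxy-3-methoxyphenyl)-6,8-dimethoxy-7-(pivaloyloxy)-1,2-dihydronaphthalene-3-carboxylate (key-step product) | COc1cc([C@H]2c3c(cc(OC)c(OC(=O)C(C)(C)C)c3OC)C=C(C(=O)OC)[C@@H]2CO[Si](c4ccccc4)(c4ccccc4)C(C)(C)C)ccc1O | intermediate
14 | (1S,2R)-2-{[(tert-butyldiphenylsilyl)oxy]methyl}-1-(4-hydroxy-3-methoxyphenyl)-3-(hydroxymethyl)-6,8-dimethoxy-1,2-dihydronaphthalen-7-ol | COc1cc([C@H]2c3c(cc(OC)c(O)c3OC)C=C(CO)[C@@H]2CO[Si](c4ccccc4)(c4ccccc4)C(C)(C)C)ccc1O | intermediate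
15 | (1S,2R)-2-{[(tert-butyldiphenylsilyl)oxy]methyl}-7-hydroxy-1-(4-hydroxy-3-methoxyphenyl)-6,8-dimethoxy-1,2-dihydronaphthalene-3-carbaldehyde | COc1cc([C@H]2c3c(cc(OC)c(O)c3OC)C=C(C=O)[C@@H]2CO[Si](c4ccccc4)(c4ccccc4)C(C)(C)C)ccc1O | intermediate
16 | (1S,2R)-7-hydroxy-1-(4-hydroxy-3-methoxyphenyl)-2-(hydroxymethyl)-6,8-dimethoxy-1,2-dihydronaphthalene-3-carbaldehyde | COc1cc([C@H]2c3c(cc(OC)c(O)c3OC)C=C(C=O)[C@@H]2CO)ccc1O | target

Total step count: 9. Longest linear sequence: 9 steps (1 to 16).

Steps most likely to fail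

Step 6 (proposed new method). Several processes can divert it:
- Ring A may capture the C1 cation before guaiacol does; the cyclic benzylic cation can then lose the C2 proton, so that ring B aromatises to a naphthalene.
- A second guaiacol may add to the quinone methide.
- Guaiacol may react through the carbon para to its methoxy group.
- Proton loss from the oxocarbenium ion may scramble C2.

The fallback uses known chemistry only, sets out from 10 and comes back at 13; the two C1–aryl bonds are made one after the other with a regiodefined aryl nucleophile. Acetal 10 is hydrolysed (aq. CF3CO2H, CH2Cl2, 0 °C) to methyl (R,E)-4-[(tert-butyldiphenylsilyl)oxy]-2-[3,5-dimethoxy-4-(pivaloyloxy)benzylidene]-3-formylbutanoate F1, which is used crude at once. Commercial 4-bromo-2-methoxyphenol (COc1cc(Br)ccc1O) is silylated (TBSCl, imidazole) to (4-bromo-2-methoxyphenoxy)(tert-butyl)dimethylsilane F2 and converted with Mg in THF into [4-(tert-butyldimethylsilyloxy)-3-methoxyphenyl]magnesium bromide F3. Addition of F3 to F1 at −78 °C should give methyl (3R,E)-3-{[(tert-butyldiphenylsilyl)oxy]methyl}-4-[4-(tert-butyldimethylsilyloxy)-3-methoxyphenyl]-2-[3,5-dimethoxy-4-(pivaloyloxy)benzylidene]-4-hydroxybutanoate F4 as a mixture of carbinol epimers. CF3CO2H in CH2Cl2 at 0 °C ionises the carbinol and ring A closes onto the exocyclic para-silyloxybenzylic cation (the classical closure of aryldihydronaphthalene lignans, trans to the C2 substituent, with no cyclic cation that could aromatise). This gives methyl (1S,2R)-1-[4-(tert-butyldimethylsilyloxy)-3-methoxyphenyl]-2-{[(tert-butyldiphenylsilyl)oxy]methyl}-6,8-dimethoxy-7-(pivaloyloxy)-1,2-dihydronaphthalene-3-carboxylate F5. KHF2 in MeOH at rt cleaves the aryl silyl ether selectively and returns 13.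

Step 4. The lithium alkoxide released by the hydride may lactonise onto the neighbouring methyl ester; hydride may also attack the ester or the pivalate, or open the hindered imide at the ring carbonyl. The fallback sets out from 8 and comes back at 9; the auxiliary leaves by thiolate acyl transfer and the reduction is split into two mild stages. EtSLi (from EtSH and n-BuLi, THF, −20 °C) should convert 8 into methyl (S,E)-2-[3,5-dimethoxy-4-(pivaloyloxy)benzylidene]-3-[(ethylsulfanyl)carbonyl]-4,4-dimethoxybutanoate F6. Fukuyama reduction (Et3SiH, Pd on carbon, acetone, rt) gives methyl (R,E)-2-[3,5-dimethoxy-4-(pivaloyloxy)benzylidene]-3-formyl-4,4-dimethoxybutanoate F7. This is reduced at once under Luche conditions (NaBH4, CeCl3·7H2O, MeOH, −78 °C, AcOH quench) to 9, so that the alkoxide exists only briefly in a cold protic medium.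

Step 8. The oxidant may attack the free phenols (phenoxyl coupling, quinone methide formation at the para-hydroxybenzylic C1) or dehydrogenate ring B to the naphthalene instead of stopping at the enal. The fallback sets out from 14 and comes back at 15; the phenols are masked and a two-electron alcohol oxidant is used. Ac2O (2.2 equiv) in aq. NaOH/THF at 0 °C acylates only the two phenoxides and should give 4-[(1S,2R)-7-acetoxy-2-{[(tert-butyldiphenylsilyl)oxy]methyl}-3-(hydroxymethyl)-6,8-dimethoxy-1,2-dihydronaphthalen-1-yl]-2-methoxyphenyl acetate F8. Dess–Martin periodinane (NaHCO3, CH2Cl2, 0 °C) oxidises the allylic alcohol to 4-[(1S,2R)-7-acetoxy-2-{[(tert-butyldiphenylsilyl)oxy]methyl}-3-formyl-6,8-dimethoxy-1,2-dihydronaphthalen-1-yl]-2-methoxyphenyl acetate F9. K2CO3 in MeOH at 0 °C removes both aryl acetates and returns 15.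

Further compounds

F1 | step 6 | methyl (R,E)-4-[(tert-butyldiphenylsilyl)oxy]-2-[3,5-dimethoxy-4-(pivaloyloxy)benzylidene]-3-formylbutanoate | O=C[C@@H](CO[Si](c1ccccc1)(c1ccccc1)C(C)(C)C)/C(C(=O)OC)=C\c1cc(OC)c(OC(=O)C(C)(C)C)c(OC)c1
F2 | step 6 | (4-bromo-2-methoxyphenoxy)(tert-butyl)dimethylsilane | COc1cc(Br)ccc1O[Si](C)(C)C(C)(C)C
F3 | step 6 | [4-(tert-butyldimethylsilyloxy)-3-methoxyphenyl]magnesium bromide | COc1cc([Mg]Br)ccc1O[Si](C)(C)C(C)(C)C
F4 | step 6 | methyl (3R,E)-3-{[(tert-butyldiphenylsilyl)oxy]methyl}-4-[4-(tert-butyldimethylsilyloxy)-3-methoxyphenyl]-2-[3,5-dimethoxy-4-(pivaloyloxy)benzylidene]-4-hydroxybutanoate (carbinol epimers) | COc1cc(C(O)[C@@H](CO[Si](c2ccccc2)(c2ccccc2)C(C)(C)C)/C(C(=O)OC)=C\c2cc(OC)c(OC(=O)C(C)(C)C)c(OC)c2)ccc1O[Si](C)(C)C(C)(C)C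
F5 | step 6 | methyl (1S,2R)-1-[4-(tert-butyldimethylsilyloxy)-3-methoxyphenyl]-2-{[(tert-butyldiphenylsilyl)oxy]methyl}-6,8-dimethoxy-7-(pivaloyloxy)-1,2-dihydronaphthalene-3-carboxylate | COc1cc([C@H]2c3c(cc(OC)c(OC(=O)C(C)(C)C)c3OC)C=C(C(=O)OC)[C@@H]2CO[Si](c4ccccc4)(c4ccccc4)C(C)(C)C)ccc1O[Si](C)(C)C(C)(C)C
F6 | step 4 | methyl (S,E)-2-[3,5-dimethoxy-4-(pivaloyloxy)benzylidene]-3-[(ethylsulfanyl)carbonyl]-4,4-dimethoxybutanoate | COC(OC)[C@@H](C(=O)SCC)/C(C(=O)OC)=C\c1cc(OC)c(OC(=O)C(C)(C)C)c(OC)c1
F7 | step 4 | methyl (R,E)-2-[3,5-dimethoxy-4-(pivaloyloxy)benzylidene]-3-formyl-4,4-dimethoxybutanoate | COC(OC)[C@@H](C=O)/C(C(=O)OC)=C\c1cc(OC)c(OC(=O)C(C)(C)C)c(OC)c1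
F8 | step 8 | 4-[(1S,2R)-7-acetoxy-2-{[(tert-butyldiphenylsilyl)oxy]methyl}-3-(hydroxymethyl)-6,8-dimethoxy-1,2-dihydronaphthalen-1-yl]-2-methoxyphenyl acetate | COc1cc([C@H]2c3c(cc(OC)c(OC(C)=O)c3OC)C=C(CO)[C@@H]2CO[Si](c4ccccc4)(c4ccccc4)C(C)(C)C)ccc1OC(C)=O
F9 | step 8 | 4-[(1S,2R)-7-acetoxy-2-{[(tert-butyldiphenylsilyl)oxy]methyl}-3-formyl-6,8-dimethoxy-1,2-dihydronaphthalen-1-yl]-2-methoxyphenyl acetate | COc1cc([C@H]2c3c(cc(OC)c(OC(C)=O)c3OC)C=C(C=O)[C@@H]2CO[Si](c4ccccc4)(c4ccccc4)C(C)(C)C)ccc1OC(C)=O
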